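## Retrosynthetic overview

1. The target comes from hydrogenolysis of its tri-O-benzyl ether; the pyranone ring (ring C, formed last) is closed by acid from a 2-aryl-3,3-dimethoxypropanone.
2. That acetal comes from oxidative 1,2-aryl shift of a 2'-hydroxychalcone.
3. The chalcone comes from a Claisen–Schmidt aldol condensation (key C–C bond) of a ring A acetophenone and a ring B chromane aldehyde.
4. The (3S)-chromanol aldehyde comes from C-4 hydride opening of a (3S,4S)-epoxide, made by Jacobsen epoxidation of a 2,2-dimethylchromene (sets the only stereocentre).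
5. The chromene ring (formed first) comes from an aryl propargyl ether Claisen rearrangement on 3,4-dihydroxybenzaldehyde; ring A comes from 2,4,6-trihydroxyacetophenone.

Assumption: the SMILES is read as (S) at C-3 of the chromane ring (the carbinol carbon), and that enantiomer is made; "chroman/chromane" means 3,4-dihydro-2H-chromene.

## Route

**Step 1**
Reactants: 1 3,4-dihydroxybenzaldehyde
Product: 2 3-(benzyloxy)-4-hydroxybenzaldehyde
Conditions: NaH (2.2 equiv), DMSO, rt; then BnCl (1.0 equiv), rt; aq HCl work-up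
Reagents that add atoms: benzyl chloride (ClCc1ccccc1)
Why: Williamson etherification of the catecholate dianion, which reacts at the more nucleophilic 3-oxide because the 4-oxide is delocalised into the para-formyl group.

**Step 2**
Reactants: 2 3-(benzyloxy)-4-hydroxybenzaldehyde; 3 3-chloro-3-methylbut-1-yne
Product: 4 3-(benzyloxy)-4-[(2-methylbut-3-yn-2-yl)oxy]benzaldehyde
Conditions: K2CO3 (2 equiv), KI, CuI (5 mol %), acetone, reflux
Reagents that add atoms: none
Why: Copper-assisted Williamson-type O-propargylation of the only free phenol by the tertiary propargylic chloride, the standard entry to aryl 1,1-dimethylpropargyl ethers.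

**Step 3**
Reactants: 4 3-(benzyloxy)-4-[(2-methylbut-3-yn-2-yl)oxy]benzaldehyde
Product: 6 8-(benzyloxy)-2,2-dimethyl-2H-chromene-6-carbaldehyde, via ortho-allenylphenol 5 (not isolated)
Conditions: N,N-diethylaniline, 190 °C
Reagents that add atoms: none
Why: Aromatic propargyl Claisen rearrangement to the single free ortho position (the other is blocked by OBn) gives the allenylphenol, which closes to the 2,2-dimethylchromene by 1,5-hydrogen shift and oxa-6π electrocyclisation.

**Step 4**
Reactants: 6 8-(benzyloxy)-2,2-dimethyl-2H-chromene-6-carbaldehyde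
Product: 7 2-[8-(benzyloxy)-2,2-dimethyl-2H-chromen-6-yl]-1,3-dioxolane
Conditions: ethylene glycol (5 equiv), PPTS (10 mol %), toluene, reflux, Dean–Stark
Reagents that add atoms: ethylene glycol (OCCO)
Why: Acid-catalysed acetalisation with azeotropic water removal masks the aldehyde against hypochlorite and hydride in the next two steps without touching the chromene or the benzyl ether.

**Step 5**
Reactants: 7 2-[8-(benzyloxy)-2,2-dimethyl-2H-chromen-6-yl]-1,3-dioxolane
Product: 8 (3S,4S)-8-(benzyloxy)-6-(1,3-dioxolan-2-yl)-3,4-epoxy-2,2-dimethylchromane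
Conditions: (S,S)-N,N'-bis(3,5-di-tert-butylsalicylidene)-1,2-cyclohexanediaminomanganese chloride, C36H52ClMnN2O2 (trivalent manganese, 5 mol %), 4-phenylpyridine N-oxide (20 mol %), aq NaOCl (pH 11.3 buffer), CH2Cl2, 0 °C
Reagents that add atoms: sodium hypochlorite ([Na+].[O-]Cl)
Why: Jacobsen–Katsuki epoxidation, for which cis-disubstituted 2,2-dimethylchromenes are the best substrate class (typically above 90% ee), with the (S,S) catalyst delivering oxygen to the face that gives the (3S,4S) epoxide and so fixing C-3 as S.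

**Step 6**
Reactants: 8 (3S,4S)-8-(benzyloxy)-6-(1,3-dioxolan-2-yl)-3,4-epoxy-2,2-dimethylchromane
Product: 10 (3S)-8-(benzyloxy)-3-hydroxy-2,2-dimethylchromane-6-carbaldehyde, via chromanol dioxolane 9 (not isolated)
Conditions: LiAlH4 (1.5 equiv), THF, 0 °C → rt; then 1 M aq HCl, THF, rt
Reagents that add atoms: water (O)
Why: SN2 hydride opening of the epoxide occurs at benzylic C-4 because C-3 is shielded by the adjacent gem-dimethyl carbon, so the C-3–O bond keeps its S configuration, and dilute acid then hydrolyses the dioxolane to the aldehyde.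

**Step 7**
Reactants: 11 2,4,6-trihydroxyacetophenone
Product: 12 1-[2,4-bis(benzyloxy)-6-hydroxyphenyl]ethanone
Conditions: BnBr (2.1 equiv), K2CO3 (2.2 equiv), DMF, rt
Reagents that add atoms: benzyl bromide (BrCc1ccccc1)
Why: Williamson etherification under mild base benzylates the para and one ortho hydroxyl, while the remaining ortho hydroxyl, hydrogen-bonded to the ketone, stays free.

**Step 8**
Reactants: 12 1-[2,4-bis(benzyloxy)-6-hydroxyphenyl]ethanone; 10 (3S)-8-(benzyloxy)-3-hydroxy-2,2-dimethylchromane-6-carbaldehyde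
Product: 14 (2E)-1-[2,4-bis(benzyloxy)-6-hydroxyphenyl]-3-[(3S)-8-(benzyloxy)-3-hydroxy-2,2-dimethylchroman-6-yl]prop-2-en-1-one, via aldol adduct 13 (not isolated)
Conditions: 50% aq KOH (excess), EtOH, rt, 48 h; cold dilute HCl work-up
Reagents that add atoms: none
Why: Claisen–Schmidt aldol condensation in which the acetophenone enolate adds to the non-enolisable aldehyde and E1cB dehydration gives the (E)-chalcone under thermodynamic control, the remote carbinol centre being unaffected.

**Step 9**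
Reactants: 14 (2E)-1-[2,4-bis(benzyloxy)-6-hydroxyphenyl]-3-[(3S)-8-(benzyloxy)-3-hydroxy-2,2-dimethylchroman-6-yl]prop-2-en-1-one
Product: 15 1-[2,4-bis(benzyloxy)-6-hydroxyphenyl]-2-[(3S)-8-(benzyloxy)-3-hydroxy-2,2-dimethylchroman-6-yl]-3,3-dimethoxypropan-1-one (about 1:1 mixture of epimers at C-2 of the propanone chain)
Conditions: Tl(NO3)3·3H2O (trivalent thallium, 1.2 equiv), MeOH/CH(OMe)3 3:1, rt
Reagents that add atoms: methanol (CO)
Why: Oxidative rearrangement of a chalcone, in which oxythallation of the enone is followed by 1,2-migration of the electron-rich para-alkoxyaryl ring with loss of monovalent thallium and methanol capture of the oxocarbenium ion; the new C-2 centre is uncontrolled and is removed in the next step.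

**Step 10**
Reactants: 15 1-[2,4-bis(benzyloxy)-6-hydroxyphenyl]-2-[(3S)-8-(benzyloxy)-3-hydroxy-2,2-dimethylchroman-6-yl]-3,3-dimethoxypropan-1-one
Product: 16 5,7-bis(benzyloxy)-3-[(3S)-8-(benzyloxy)-3-hydroxy-2,2-dimethylchroman-6-yl]-4H-chromen-4-one
Conditions: 10% aq HCl (cat.), MeOH, 65 °C, 2 h
Reagents that add atoms: none
Why: Acid-catalysed transacetalisation by the ortho phenol followed by elimination of methanol (cyclodehydration) closes the pyranone ring and makes the former C-2 centre sp2, giving the isoflavone.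

**Step 11**
Reactants: 16 5,7-bis(benzyloxy)-3-[(3S)-8-(benzyloxy)-3-hydroxy-2,2-dimethylchroman-6-yl]-4H-chromen-4-one
Product: 17 5,7-dihydroxy-3-[(3S)-3,8-dihydroxy-2,2-dimethylchroman-6-yl]-4H-chromen-4-one
Conditions: H2 (1 atm), 10% Pd/C, EtOAc/MeOH, rt, stopped at full debenzylation
Reagents that add atoms: none
Why: Catalytic hydrogenolysis cleaves the three aryl benzyl ethers much faster than it reduces the chromone double bond, and no bond at the carbinol stereocentre is touched.

## Compound list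

1 | 3,4-dihydroxybenzaldehyde | O=Cc1ccc(O)c(O)c1 | starting material
2 | 3-(benzyloxy)-4-hydroxybenzaldehyde | O=Cc1ccc(O)c(OCc2ccccc2)c1 | intermediate
3 | 3-chloro-3-methylbut-1-yne | CC(C)(Cl)C#C | starting material
4 | 3-(benzyloxy)-4-[(2-methylbut-3-yn-2-yl)oxy]benzaldehyde | O=Cc1ccc(OC(C)(C)C#C)c(OCc2ccccc2)c1 | intermediate
5 | 3-(benzyloxy)-4-hydroxy-5-(3-methylbuta-1,2-dien-1-yl)benzaldehyde | O=Cc1cc(C=C=C(C)C)c(O)c(OCc2ccccc2)c1 | intermediate (not isolated)
6 | 8-(benzyloxy)-2,2-dimethyl-2H-chromene-6-carbaldehyde | CC1(C)C=Cc2cc(C=O)cc(OCc3ccccc3)c2O1 | intermediate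
7 | 2-[8-(benzyloxy)-2,2-dimethyl-2H-chromen-6-yl]-1,3-dioxolane | CC1(C)C=Cc2cc(C3OCCO3)cc(OCc3ccccc3)c2O1 | intermediate
8 | (3S,4S)-8-(benzyloxy)-6-(1,3-dioxolan-2-yl)-3,4-epoxy-2,2-dimethylchromane | CC1(C)Oc2c(OCc3ccccc3)cc(C3OCCO3)cc2[C@@H]4O[C@@H]41 | intermediate
9 | (3S)-8-(benzyloxy)-6-(1,3-dioxolan-2-yl)-2,2-dimethylchroman-3-ol | CC1(C)Oc2c(OCc3ccccc3)cc(C3OCCO3)cc2C[C@@H]1O | intermediate (not isolated)
10 | (3S)-8-(benzyloxy)-3-hydroxy-2,2-dimethylchromane-6-carbaldehyde | CC1(C)Oc2c(OCc3ccccc3)cc(C=O)cc2C[C@@H]1O | intermediate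
11 | 2,4,6-trihydroxyacetophenone | CC(=O)c1c(O)cc(O)cc1O | starting material
12 | 1-[2,4-bis(benzyloxy)-6-hydroxyphenyl]ethanone | CC(=O)c1c(O)cc(OCc2ccccc2)cc1OCc1ccccc1 | intermediate
13 | 1-[2,4-bis(benzyloxy)-6-hydroxyphenyl]-3-[(3S)-8-(benzyloxy)-3-hydroxy-2,2-dimethylchroman-6-yl]-3-hydroxypropan-1-one (both carbinol epimers) | CC1(C)Oc2c(OCc3ccccc3)cc(C(O)CC(=O)c3c(O)cc(OCc4ccccc4)cc3OCc3ccccc3)cc2C[C@@H]1O | intermediate (not isolated)
14 | (2E)-1-[2,4-bis(benzyloxy)-6-hydroxyphenyl]-3-[(3S)-8-(benzyloxy)-3-hydroxy-2,2-dimethylchroman-6-yl]prop-2-en-1-one | CC1(C)Oc2c(OCc3ccccc3)cc(/C=C/C(=O)c3c(O)cc(OCc4ccccc4)cc3OCc3ccccc3)cc2C[C@@H]1O | intermediate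
15 | 1-[2,4-bis(benzyloxy)-6-hydroxyphenyl]-2-[(3S)-8-(benzyloxy)-3-hydroxy-2,2-dimethylchroman-6-yl]-3,3-dimethoxypropan-1-one (epimers at C-2 of the chain) | CC1(C)Oc2c(OCc3ccccc3)cc(C(C(OC)OC)C(=O)c3c(O)cc(OCc4ccccc4)cc3OCc3ccccc3)cc2C[C@@H]1O | intermediate
16 | 5,7-bis(benzyloxy)-3-[(3S)-8-(benzyloxy)-3-hydroxy-2,2-dimethylchroman-6-yl]-4H-chromen-4-one | CC1(C)Oc2c(OCc3ccccc3)cc(-c3coc4cc(OCc5ccccc5)cc(OCc5ccccc5)c4c3=O)cc2C[C@@H]1O | intermediate
17 | 5,7-dihydroxy-3-[(3S)-3,8-dihydroxy-2,2-dimethylchroman-6-yl]-4H-chromen-4-one | CC1(C)Oc2c(O)cc(-c3coc4cc(O)cc(O)c4c3=O)cc2C[C@@H]1O | target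

## Step count and risks

Total steps: 11. Longest linear sequence: 10 (steps 1–6, then 8–11); step 7 is the one-step side branch to ring A.

**Step 1 (site-selective mono-benzylation).** The risk is a mixture of 3-O-, 4-O- and di-benzyl ethers. The fallback replaces dianion control with a protect–benzylate–deprotect sequence. It sets out from compound 1. Monoanion alkylation at the more acidic 4-OH (allyl bromide, NaHCO3, NaI, DMF, 40 °C) gives 4-(allyloxy)-3-hydroxybenzaldehyde F1. Benzylation of the remaining phenol (BnBr, K2CO3, DMF) gives 4-(allyloxy)-3-(benzyloxy)benzaldehyde F2. Deallylation with Pd(PPh3)4 (zerovalent palladium, catalytic) and morpholine in THF returns to the route at compound 2.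

**Step 6 (hydride opening of the epoxide).** The risk is that aluminium Lewis acidity ionises the electron-rich benzylic epoxide; rearrangement to a chromanone followed by reduction would erode the ee or give regioisomers. The fallback avoids hydride at the epoxide and removes the C-4 oxygen through a soft nucleophile and a radical reduction. It sets out from compound 8. PhSeSePh/NaBH4 in EtOH (0 °C → rt) opens the epoxide by SN2 at C-4 to give (3R,4R)-8-(benzyloxy)-6-(1,3-dioxolan-2-yl)-2,2-dimethyl-4-(phenylselanyl)chroman-3-ol F3, with the C-3 oxygen untouched. Bu3SnH with catalytic AIBN in toluene at 80 °C then cleaves the C–Se bond and comes back to the route at compound 9, which is hydrolysed to 10 as before.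

**Step 9 (thallium-mediated aryl shift).** The risk is competing aurone or flavone formation from the free 2'-hydroxychalcone, or over-oxidation. The fallback replaces the oxidative aryl shift with the chalcone epoxide/acyl-shift route. It sets out from compound 14. Benzylation of the chelated phenol (BnBr, K2CO3, DMF, 60 °C) gives (2E)-3-[(3S)-8-(benzyloxy)-3-hydroxy-2,2-dimethylchroman-6-yl]-1-[2,4,6-tris(benzyloxy)phenyl]prop-2-en-1-one F4. Weitz–Scheffer epoxidation (30% H2O2, NaOH, MeOH/THF, 0 °C → rt) gives the trans-epoxide [3-[(3S)-8-(benzyloxy)-3-hydroxy-2,2-dimethylchroman-6-yl]oxiran-2-yl][2,4,6-tris(benzyloxy)phenyl]methanone F5 as a diastereomer mixture. BF3·OEt2 in CH2Cl2 at 0 °C opens it at the benzylic carbon with 1,2-aroyl shift to 2-[(3S)-8-(benzyloxy)-3-hydroxy-2,2-dimethylchroman-6-yl]-3-oxo-3-[2,4,6-tris(benzyloxy)phenyl]propanal F6. Hydrogenolysis (H2, Pd/C, EtOAc/MeOH, trace HCl) removes all four benzyl groups, and the freed ortho phenol cyclodehydrates onto the formyl group. This comes back to the route at compound 17, bypassing 15 and 16.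

## Further compounds

F1 | step 1 | 4-(allyloxy)-3-hydroxybenzaldehyde | O=Cc1ccc(OCC=C)c(O)c1
F2 | step 1 | 4-(allyloxy)-3-(benzyloxy)benzaldehyde | O=Cc1ccc(OCC=C)c(OCc2ccccc2)c1
F3 | step 6 | (3R,4R)-8-(benzyloxy)-6-(1,3-dioxolan-2-yl)-2,2-dimethyl-4-(phenylselanyl)chroman-3-ol | CC1(C)Oc2c(OCc3ccccc3)cc(C3OCCO3)cc2[C@@H]([Se]c2ccccc2)[C@@H]1O
F4 | step 9 | (2E)-3-[(3S)-8-(benzyloxy)-3-hydroxy-2,2-dimethylchroman-6-yl]-1-[2,4,6-tris(benzyloxy)phenyl]prop-2-en-1-one | CC1(C)Oc2c(OCc3ccccc3)cc(/C=C/C(=O)c3c(OCc4ccccc4)cc(OCc4ccccc4)cc3OCc3ccccc3)cc2C[C@@H]1O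
F5 | step 9 | [3-[(3S)-8-(benzyloxy)-3-hydroxy-2,2-dimethylchroman-6-yl]oxiran-2-yl][2,4,6-tris(benzyloxy)phenyl]methanone (trans-epoxide, both diastereomers) | CC1(C)Oc2c(OCc3ccccc3)cc(C3OC3C(=O)c3c(OCc4ccccc4)cc(OCc4ccccc4)cc3OCc3ccccc3)cc2C[C@@H]1O
F6 | step 9 | 2-[(3S)-8-(benzyloxy)-3-hydroxy-2,2-dimethylchroman-6-yl]-3-oxo-3-[2,4,6-tris(benzyloxy)phenyl]propanal (epimers at C-2) | CC1(C)Oc2c(OCc3ccccc3)cc(C(C=O)C(=O)c3c(OCc4ccccc4)cc(OCc4ccccc4)cc3OCc3ccccc3)cc2C[C@@H]1O
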